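## The problem

Compound 24 (CNP0212387.1) is a hexasubstituted benzene. Ring carbons C4a and C8a carry the fused 2,2-dimethyl-2H-pyran, C5 and C7 carry hydroxyls, C8 carries the (2S)-2-methylbutanoyl group, and C6 carries a methylene that ends at C3 of a 6-ethyl-4-hydroxy-5-methylpyran-2-one. No two ring positions are equivalent, so the central question is which of the three phloroglucinol oxygens becomes the pyran oxygen O1 relative to the acyl group and the bridge. The only stereocentre lies alpha to the aryl ketone, far from every other functional group. Nothing can induce it and it can direct nothing, so it has to be bought as (2S)-2-methylbutanoic acid 9 and then kept away from enolising conditions. The C3=C4 chromene bond rules out hydrogenolysis, strong Lewis acids and hot mineral acid. The free phenols are oxidation-prone, and the acidic 4-hydroxypyranone quenches organometallic reagents. The enabling feature is that the bridge carbon sits on C6, para to C8a–O1 and between the two phenolic oxygens. If that carbon is carried as a formyl group, the arene is phloroglucinaldehyde 1. Its one oxygen that does not neighbour the formyl group is the future O1, and the two carbons ortho to that oxygen are mirror images. A propargyl ether on that oxygen can therefore give only the required chromene, and C8 is left as the single open ring carbon for the acyl group.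

## Retrosynthesis

**24 from 23.** The last operation cuts only the two O–CH2OCH3 bonds of bis(methoxymethyl) ether 23. Acetal protection is preferred to benzyl ethers, whose hydrogenolysis would saturate C3=C4, and to methyl ethers, whose removal needs boron halides that attack the chromene. The same two groups also serve earlier as caps in the ring-forming step and as directors for metalation. The forward reaction must be a mild acid methanolysis that leaves the chromene, the lactone and the stereocentre alone.

**23 from 15 and 21.** The bond between the bridge carbon and pyranone C3 is cut, giving aldehyde 15 and pyranone 21. The neighbouring cut, arene C6–CH2, would call for a reactive methylene-pyrandione to attack a free phloroglucinol carbon; that returns the regiochemical question to an acyl-first arene. Here the bridge carbon is already in place as the formyl group. The forward step is a condensation to alkylidene 22 followed in the same flask by conjugate hydride transfer. The phenols stay capped at this stage, so that no ortho hydroxyl can attack the lactone carbonyl of 22 and divert it to a coumarin.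

**21 from 18 and 19, and 18 from 16.** The pyranone is cut at C4–C5 and O1–C2. This gives malonyl dichloride 19 as the three-carbon unit and silyl enol ether 18 of pentan-3-one 16, which is symmetric and so gives one enol ether constitution. The forward reaction is C-acylation then lactonisation through acid chloride 20. It is done at the start on cheap material.

**15 from 8 and 11, and 11 from 9.** The C8–acyl bond is cut. Friedel–Crafts or Fries chemistry on the free phenol would need Lewis acids that the chromene does not tolerate. In 8, C8–H is the only arene hydrogen and lies between O1 and the C7 acetal oxygen, so directed lithiation is unambiguous. The formyl group must be masked, and a transient lithium alpha-amino alkoxide (12) does this without an isolated, acid-labile acetal next to the MOM ethers. Weinreb amide 11, one step from acid 9, delivers the intact stereocentre and stops at the ketone stage through chelate 14.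

**8 from 4 (key disconnection).** The C4–C4a and O1–C2 bonds are cut, which reveals aryl 1,1-dimethylpropargyl ether 4. The competing way to a chromene, condensation of a free phenol with an unsaturated C5 aldehyde, has to choose between three oxygens. In 4 the ether oxygen is the only one that can become O1, because the other two are capped, and the two ortho carbons are equivalent. The precursor has no ring beyond the benzene. The forward reaction is a purely thermal cascade.

**4 from 3, and 3 from 1 and 2.** Two O–CH2 bonds and then the aryl O–C(CH3)2 bond are cut, leading to aldehyde 1 and chloride 2. Alkylation must pick the 4-hydroxyl. It is the most acidic hydroxyl and the only one that cannot hydrogen-bond to the formyl group.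

## Roads not taken

**Alternative 1:** The benzene ring itself is cut at C8–C7, leading back to tetraketide pyranone A1. In the forward direction magnesium methoxide would open the lactone and the side-chain methylene would attack the former lactone carbonyl in a Claisen-type closure, giving acylphloroglucinol A2.
- Merits: the route is biomimetic, the acyl group and its stereocentre arrive with the ring, and no organometallic acylation of a crowded arene is needed. In that respect it is better than the chosen plan.
- Weak points: A2 is a simple symmetric ketone, so the ring construction solves no problem that direct C-acylation would not. The stereocentre spends the key step alpha to a ketone in hot alkoxide. Above all, A2 leaves the real difficulty open. The target needs an oxygen next to the acyl group as O1 and the carbon para to it for the bridge, but chromene formation on A2 is expected to use the unchelated, more acidic para hydroxyl and so give the 6-acyl constitution.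
- Comparison: the chosen plan accepts a late aryllithium acylation (step 5), and in return the regiochemistry is fixed by symmetry and capping.

**Alternative 2:** Two ring bonds, C8–C8a and C6–C7, are cut. Forward, 3-ethoxycyclobutenone A3 would open to a vinylketene, add to siloxyalkyne A4, and after four-electron opening and six-electron closure give phenol A5.
- Merits: A5 has all three oxygens differentiated, a single free phenol as the future O1, and only one free ortho carbon, so chromene regiochemistry is as secure as in the chosen plan. The side-chain carbon skeleton is installed without a late organolithium step, which is an advantage.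
- Weak points: A4 needs a multistep chiral-pool preparation. The benzylic silyl ether must later be unmasked and oxidised next to the stereocentre. The bridge carbon is still missing and has to be introduced between two oxygens. The ethyl ether must be cleaved at the end under conditions the chromene is unlikely to survive.
- Comparison: the chosen plan has roughly half the step count, uses commercial building blocks and needs no ether cleavage harsher than acetal methanolysis.

**Alternative 3:** The pyranone is cut at C4–C5 and O1–C2 at the end of the synthesis. Forward, benzylmalonyl dichloride A6 would C-acylate silyl enol ether 18 and the resulting enol would close onto the second acid chloride, giving diacetate A7, which is deacetylated to 24.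
- Merits: the bridge C–C bond comes from an ordinary malonate alkylation, not from condensation at a di-ortho-substituted aldehyde. That bond formation is more certain than step 8.
- Weak points: A6 takes four or five operations from an aldehyde such as 15 (reduction, activation, malonate alkylation, hydrolysis, chlorination). Its formation and use release hydrogen chloride beside the chromene. The phenols must be acetylated. The least efficient ring construction of the route is placed last, on the most valuable intermediate.
- Comparison: the chosen plan uses the same acid chloride and enol ether chemistry at the outset on 19 (step 7), and joins two finished halves in a single flask.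

Key step: step 3

## Route

Assumption: phenoxide salts formed on deprotonation of 1 and 3 are treated as ionised forms of those compounds and are not numbered. Enol ether 18 is used as an E/Z mixture, since both isomers converge on 21.

Step 1
Reactants: 1 2,4,6-trihydroxybenzaldehyde; 2 3-chloro-3-methylbut-1-yne
Product: 3 2,6-dihydroxy-4-[(2-methylbut-3-yn-2-yl)oxy]benzaldehyde
Conditions: K2CO3, KI (cat.), CuI (cat.), acetone, 55 °C
Reagents that add atoms: none
Why: Copper-assisted O-propargylation (Williamson-type etherification) with about one equivalent of 2. The 4-hydroxyl is the most acidic and the only one that cannot chelate the formyl group, so it should be alkylated in preference to the two flanking hydroxyls.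

Step 2
Reactants: 3 2,6-dihydroxy-4-[(2-methylbut-3-yn-2-yl)oxy]benzaldehyde
Product: 4 2,6-bis(methoxymethoxy)-4-[(2-methylbut-3-yn-2-yl)oxy]benzaldehyde
Conditions: NaH, MOMCl, DMF, 0 °C to rt
Reagents that add atoms: chloromethyl methyl ether, COCCl
Why: Standard phenol O-alkylation to MOM ethers; the phenoxides are needed because the remaining hydroxyl is chelated after the first alkylation. Capping both flanking oxygens leaves the ether oxygen as the only one that can close the pyran in step 3.

Step 3
Reactants: 4 2,6-bis(methoxymethoxy)-4-[(2-methylbut-3-yn-2-yl)oxy]benzaldehyde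
Product: 8 5,7-bis(methoxymethoxy)-2,2-dimethyl-2H-chromene-6-carbaldehyde, via allenyl dienone 5 (not isolated), via allenyl phenol 6 (not isolated), via ortho-quinone methide 7 (not isolated)
Conditions: o-xylene, 140 °C
Reagents that add atoms: none
Why: A thermal aromatic propargyl Claisen [3,3] shift moves the propargyl unit to an ortho carbon, forming the C4–C4a bond and dienone 5, which enolises to allenyl phenol 6. A 1,5-hydrogen shift from the new phenol O–H to the central allene carbon gives the Z-configured vinyl ortho-quinone methide 7; the Z geometry follows from the cyclic transition state of the hydrogen transfer. Thermal disrotatory oxa-6π electrocyclisation of this 1-oxatriene then re-forms O1–C2 and closes the six-membered 2H-pyran. The closest known reaction type is the thermal rearrangement of aryl 1,1-dimethylpropargyl ethers to 2,2-dimethyl-2H-chromenes, which the geminal methyl groups accelerate. No stereocentre is created: C2 carries two methyl groups and the sp3 carbon of 5 is lost on enolisation. The step needs a single regiochemical outcome; this is secured because the two ortho carbons are related by the mirror plane through the formyl carbon and the ether oxygen, and because the only free oxygen in 6 and 7 is the former ether oxygen. The formyl group therefore ends on C6 and the one remaining arene hydrogen on C8.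

Step 4
Reactants: 9 (2S)-2-methylbutanoic acid
Product: 11 (2S)-N-methoxy-N,2-dimethylbutanamide, via acyl imidazole 10 (not isolated)
Conditions: CDI, CH2Cl2, 0 °C to rt; MeNHOMe·HCl, rt
Reagents that add atoms: N,O-dimethylhydroxylamine hydrochloride, CNOC.Cl
Why: Weinreb amide formation through the acyl imidazole. Activation is neutral and no ketene or strongly basic stage intervenes, so the alpha stereocentre of 9 should be carried over unchanged.

Step 5
Reactants: 8 5,7-bis(methoxymethoxy)-2,2-dimethyl-2H-chromene-6-carbaldehyde; 11 (2S)-N-methoxy-N,2-dimethylbutanamide
Product: 15 5,7-bis(methoxymethoxy)-2,2-dimethyl-8-[(2S)-2-methylbutanoyl]-2H-chromene-6-carbaldehyde, via lithium amino alkoxide 12 (not isolated), via C8-lithiated amino alkoxide 13 (not isolated), via dilithium tetrahedral adduct 14 (not isolated)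
Conditions: N-methylpiperazine, n-BuLi, THF, −20 °C; n-BuLi, TMEDA, −20 to 0 °C; 11, −78 to 0 °C; aq NH4Cl
Reagents that add atoms: none
Why: In situ protection of the aldehyde as a lithium alpha-amino alkoxide, then directed ortho-lithiation at C8, the only arene C–H, which is flanked by O1 and the C7 acetal oxygen, then Weinreb ketone synthesis. The chelated adduct 14 collapses to ketone and aldehyde only on aqueous quench, so the stereocentre from 11 never sits next to a free ketone under basic conditions.

Step 6
Reactants: 16 pentan-3-one
Product: 18 trimethyl(pent-2-en-3-yloxy)silane, via lithium enolate 17 (not isolated)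
Conditions: LDA, THF, −78 °C; TMSCl, −78 °C to rt
Reagents that add atoms: chlorotrimethylsilane, C[Si](C)(C)Cl
Why: Kinetic enolisation and O-silylation of a symmetric ketone, which can give only one enol ether constitution. The E/Z ratio is irrelevant because the double bond ends inside the pyranone ring.

Step 7
Reactants: 18 trimethyl(pent-2-en-3-yloxy)silane; 19 propanedioyl dichloride (malonyl dichloride)
Product: 21 6-ethyl-4-hydroxy-5-methyl-2H-pyran-2-one, via diketo acid chloride 20 (not isolated)
Conditions: Et2O, −78 °C to rt
Reagents that add atoms: none
Why: Known pyranone synthesis from silyl enol ethers and malonyl dichloride: C-acylation of the enol ether with loss of the silyl chloride, then lactonisation of the ketone enol onto the second acid chloride and tautomerisation to the 4-hydroxypyranone.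

Step 8
Reactants: 15 5,7-bis(methoxymethoxy)-2,2-dimethyl-8-[(2S)-2-methylbutanoyl]-2H-chromene-6-carbaldehyde; 21 6-ethyl-4-hydroxy-5-methyl-2H-pyran-2-one
Product: 23 3-({5,7-bis(methoxymethoxy)-2,2-dimethyl-8-[(2S)-2-methylbutanoyl]-2H-chromen-6-yl}methyl)-6-ethyl-4-hydroxy-5-methyl-2H-pyran-2-one, via alkylidene pyrandione 22 (not isolated)
Conditions: L-proline (20 mol%), Hantzsch ester, EtOH, 25–50 °C
Reagents that add atoms: none
Why: Organocatalytic three-component reductive alkylation: amine-catalysed Knoevenagel condensation of the cyclic 1,3-dicarbonyl with the aldehyde, then conjugate hydride transfer from the dihydropyridine to the highly electrophilic alkylidene 22. The capped phenols cannot attack 22, the hindered aryl ketone and the chromene alkene are not hydride acceptors, and the bridge carbon becomes a CH2, so no stereocentre is formed.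

Step 9
Reactants: 23 3-({5,7-bis(methoxymethoxy)-2,2-dimethyl-8-[(2S)-2-methylbutanoyl]-2H-chromen-6-yl}methyl)-6-ethyl-4-hydroxy-5-methyl-2H-pyran-2-one
Product: 24 3-({5,7-dihydroxy-2,2-dimethyl-8-[(2S)-2-methylbutanoyl]-2H-chromen-6-yl}methyl)-6-ethyl-4-hydroxy-5-methyl-2H-pyran-2-one
Conditions: 3 M aq HCl, MeOH, 40 °C
Reagents that add atoms: none
Why: Acid-catalysed acetal methanolysis of aryl MOM ethers. The conditions are mild enough that the trisubstituted chromene alkene, the lactone and the ketone alpha stereocentre should be unaffected.

## Compound list

1 | 2,4,6-trihydroxybenzaldehyde | O=Cc1c(O)cc(O)cc1O | starting material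
2 | 3-chloro-3-methylbut-1-yne | CC(C)(Cl)C#C | starting material
3 | 2,6-dihydroxy-4-[(2-methylbut-3-yn-2-yl)oxy]benzaldehyde | O=Cc1c(O)cc(OC(C)(C)C#C)cc1O | intermediate
4 | 2,6-bis(methoxymethoxy)-4-[(2-methylbut-3-yn-2-yl)oxy]benzaldehyde | O=Cc1c(OCOC)cc(OC(C)(C)C#C)cc1OCOC | intermediate
5 | 2,6-bis(methoxymethoxy)-3-(3-methylbuta-1,2-dien-1-yl)-4-oxocyclohexa-1,5-diene-1-carbaldehyde (racemic at C3) | O=CC1=C(OCOC)C(C=C=C(C)C)C(=O)C=C1OCOC | intermediate (not isolated)
6 | 4-hydroxy-2,6-bis(methoxymethoxy)-3-(3-methylbuta-1,2-dien-1-yl)benzaldehyde | O=Cc1c(OCOC)cc(O)c(C=C=C(C)C)c1OCOC | intermediate (not isolated)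
7 | (3Z)-2,6-bis(methoxymethoxy)-3-(3-methylbut-2-en-1-ylidene)-4-oxocyclohexa-1,5-diene-1-carbaldehyde | O=CC1=C(OCOC)/C(=C/C=C(C)C)C(=O)C=C1OCOC | intermediate (not isolated)
8 | 5,7-bis(methoxymethoxy)-2,2-dimethyl-2H-chromene-6-carbaldehyde | O=Cc1c(OCOC)c2c(cc1OCOC)OC(C)(C)C=C2 | intermediate
9 | (2S)-2-methylbutanoic acid | CC[C@H](C)C(=O)O | starting material
10 | (2S)-1-(1H-imidazol-1-yl)-2-methylbutan-1-one | CC[C@H](C)C(=O)n1ccnc1 | intermediate (not isolated)
11 | (2S)-N-methoxy-N,2-dimethylbutanamide | CC[C@H](C)C(=O)N(C)OC | intermediate
12 | lithium [5,7-bis(methoxymethoxy)-2,2-dimethyl-2H-chromen-6-yl](4-methylpiperazin-1-yl)methanolate (carbinol carbon unspecified) | [Li+].[O-]C(N1CCN(C)CC1)c1c(OCOC)c2c(cc1OCOC)OC(C)(C)C=C2 | intermediate (not isolated)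
13 | lithium [8-lithio-5,7-bis(methoxymethoxy)-2,2-dimethyl-2H-chromen-6-yl](4-methylpiperazin-1-yl)methanolate | [Li+].[O-]C(N1CCN(C)CC1)c1c(OCOC)c2c(c([Li])c1OCOC)OC(C)(C)C=C2 | intermediate (not isolated)
14 | dilithium (2S)-1-{5,7-bis(methoxymethoxy)-2,2-dimethyl-6-[(4-methylpiperazin-1-yl)oxidomethyl]-2H-chromen-8-yl}-1-[methoxy(methyl)amino]-2-methylbutan-1-olate (both hemiaminal carbons unspecified) | [Li+].[Li+].[O-]C(N1CCN(C)CC1)c1c(OCOC)c2c(c(C([O-])(N(C)OC)[C@@H](C)CC)c1OCOC)OC(C)(C)C=C2 | intermediate (not isolated)
15 | 5,7-bis(methoxymethoxy)-2,2-dimethyl-8-[(2S)-2-methylbutanoyl]-2H-chromene-6-carbaldehyde | O=Cc1c(OCOC)c2c(c(C(=O)[C@@H](C)CC)c1OCOC)OC(C)(C)C=C2 | intermediate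
16 | pentan-3-one | CCC(=O)CC | starting material
17 | lithium pent-2-en-3-olate | CC=C(CC)[O-].[Li+] | intermediate (not isolated)
18 | trimethyl(pent-2-en-3-yloxy)silane (E/Z mixture) | CC=C(CC)O[Si](C)(C)C | intermediate
19 | propanedioyl dichloride (malonyl dichloride) | O=C(Cl)CC(=O)Cl | starting material
20 | 4-methyl-3,5-dioxoheptanoyl chloride (racemic) | CCC(=O)C(C)C(=O)CC(=O)Cl | intermediate (not isolated)
21 | 6-ethyl-4-hydroxy-5-methyl-2H-pyran-2-one | CCc1oc(=O)cc(O)c1C | intermediate
22 | 3-({5,7-bis(methoxymethoxy)-2,2-dimethyl-8-[(2S)-2-methylbutanoyl]-2H-chromen-6-yl}methylidene)-6-ethyl-5-methyl-2H-pyran-2,4(3H)-dione (alkene geometry unspecified) | CCC1=C(C)C(=O)C(=Cc2c(OCOC)c3c(c(C(=O)[C@@H](C)CC)c2OCOC)OC(C)(C)C=C3)C(=O)O1 | intermediate (not isolated)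
23 | 3-({5,7-bis(methoxymethoxy)-2,2-dimethyl-8-[(2S)-2-methylbutanoyl]-2H-chromen-6-yl}methyl)-6-ethyl-4-hydroxy-5-methyl-2H-pyran-2-one | CCc1oc(=O)c(Cc2c(OCOC)c3c(c(C(=O)[C@@H](C)CC)c2OCOC)OC(C)(C)C=C3)c(O)c1C | intermediate
24 | 3-({5,7-dihydroxy-2,2-dimethyl-8-[(2S)-2-methylbutanoyl]-2H-chromen-6-yl}methyl)-6-ethyl-4-hydroxy-5-methyl-2H-pyran-2-one | CCc1oc(=O)c(Cc2c(O)c3c(c(C(=O)[C@@H](C)CC)c2O)OC(C)(C)C=C3)c(O)c1C | target

## Step count and risk

Total step count: 9. Longest linear sequence: 6 steps (steps 1, 2, 3, 5, 8, 9, from 1). Steps 4, 6 and 7 prepare the two side branches.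

**Step 3 (key step).** The tertiary propargyl ether may fragment by ionisation or elimination before the [3,3] shift. Once phenol 6 is present the acetals may be lost at 140 °C, or the allenyl phenol may close in the 5-exo sense to a benzofuran instead of undergoing the hydrogen shift. The fallback sets out from 4 and changes the mechanism: cationic gold(I) catalysis (Ph3PAuNTf2, CH2Cl2, rt) should effect direct 6-endo hydroarylation of the alkyne by either of the equivalent ortho carbons. This makes the same C4–C4a bond with the ether left intact and comes back to the route at 8 without any new compound.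

**Step 5.** Masking of the twisted, di-ortho-substituted formyl group may be incomplete, so that butyllithium adds to the aldehyde. Surplus butyllithium may consume amide 11, and the hindered aryllithium may deprotonate 11 instead of adding to it. The fallback sets out from 8 and replaces the transient mask by an isolated one. Condensation with N,N′-dimethylethane-1,2-diamine without acid (toluene, MgSO4) should give 2-[5,7-bis(methoxymethoxy)-2,2-dimethyl-2H-chromen-6-yl]-1,3-dimethylimidazolidine F1. Lithiation at C8 with one equivalent of s-BuLi and addition to 11 should give (2S)-1-[6-(1,3-dimethylimidazolidin-2-yl)-5,7-bis(methoxymethoxy)-2,2-dimethyl-2H-chromen-8-yl]-2-methylbutan-1-one F2. Hydrolysis of the aminal on wet silica or with cold dilute oxalic acid, which the MOM ethers tolerate, comes back to the route at 15.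

**Step 8.** Condensation at the crowded formyl group may be slow. Reduction of the proline iminium (reductive amination) or Michael addition of a second molecule of 21 to 22 could then overtake the intended sequence. The fallback sets out from 15 and avoids the condensation altogether. Sodium borohydride at −40 °C should reduce only the aldehyde, because the ketone is di-ortho-substituted and alpha-branched, to give (2S)-1-[6-(hydroxymethyl)-5,7-bis(methoxymethoxy)-2,2-dimethyl-2H-chromen-8-yl]-2-methylbutan-1-one F3. Acid-catalysed benzylation of 21 (TsOH cat., nitromethane, rt to 50 °C) through the dialkoxy-stabilised benzylic cation then comes back to the route at 23. Any acetal lost on the way only anticipates step 9.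

**Step 1.** Alkylation may also occur at a flanking hydroxyl, twice, or on a ring carbon, and the tertiary chloride may react slowly, so that conversion and selectivity are both poor. The fallback sets out from 1 and separates selection from alkylation. The bulky silyl chloride TIPSCl with imidazole should select the unhindered 4-hydroxyl to give 2,6-dihydroxy-4-[(triisopropylsilyl)oxy]benzaldehyde F4. Capping with NaH and MOMCl should give 2,6-bis(methoxymethoxy)-4-[(triisopropylsilyl)oxy]benzaldehyde F5, and fluoride should release 4-hydroxy-2,6-bis(methoxymethoxy)benzaldehyde F6. Its single hydroxyl is then alkylated with 2 under the conditions of step 1, and the sequence comes back to the route at 4.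

**Step 7.** O-acylation of the enol ether, double acylation, or oligomerisation through a chlorocarbonyl ketene may erode the yield of pyranone. The fallback sets out from 16 and builds the same carbon chain by carbanion chemistry. Claisen condensation with ethyl acetate (NaH) should give 3-methylhexane-2,4-dione F7. Its dianion (two equivalents of LDA) should be carboxylated at the terminal methyl by carbon dioxide to give 4-methyl-3,5-dioxoheptanoic acid F8. Cyclodehydration with carbonyldiimidazole comes back to the route at 21.

## Further compounds

F0 | step 3 | none | none
F1 | step 5 | 2-[5,7-bis(methoxymethoxy)-2,2-dimethyl-2H-chromen-6-yl]-1,3-dimethylimidazolidine | CN1CCN(C)C1c1c(OCOC)c2c(cc1OCOC)OC(C)(C)C=C2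
F2 | step 5 | (2S)-1-[6-(1,3-dimethylimidazolidin-2-yl)-5,7-bis(methoxymethoxy)-2,2-dimethyl-2H-chromen-8-yl]-2-methylbutan-1-one | CN1CCN(C)C1c1c(OCOC)c2c(c(C(=O)[C@@H](C)CC)c1OCOC)OC(C)(C)C=C2
F3 | step 8 | (2S)-1-[6-(hydroxymethyl)-5,7-bis(methoxymethoxy)-2,2-dimethyl-2H-chromen-8-yl]-2-methylbutan-1-one | OCc1c(OCOC)c2c(c(C(=O)[C@@H](C)CC)c1OCOC)OC(C)(C)C=C2
F4 | step 1 | 2,6-dihydroxy-4-[(triisopropylsilyl)oxy]benzaldehyde | O=Cc1c(O)cc(O[Si](C(C)C)(C(C)C)C(C)C)cc1O
F5 | step 1 | 2,6-bis(methoxymethoxy)-4-[(triisopropylsilyl)oxy]benzaldehyde | O=Cc1c(OCOC)cc(O[Si](C(C)C)(C(C)C)C(C)C)cc1OCOC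
F6 | step 1 | 4-hydroxy-2,6-bis(methoxymethoxy)benzaldehyde | O=Cc1c(OCOC)cc(O)cc1OCOC
F7 | step 7 | 3-methylhexane-2,4-dione | CCC(=O)C(C)C(C)=O
F8 | step 7 | 4-methyl-3,5-dioxoheptanoic acid | CCC(=O)C(C)C(=O)CC(=O)O
A1 | alternative 1 | 4-hydroxy-6-[(3S)-3-methyl-2-oxopentyl]-2H-pyran-2-one | CC[C@H](C)C(=O)Cc1cc(O)cc(=O)o1
A2 | alternative 1 | (2S)-2-methyl-1-(2,4,6-trihydroxyphenyl)butan-1-one | CC[C@H](C)C(=O)c1c(O)cc(O)cc1O
A3 | alternative 2 | 3-ethoxycyclobut-2-en-1-one | CCOC1=CC(=O)C1
A4 | alternative 2 | tert-butyldimethyl({(3S,4S)-4-methyl-1-[(triisopropylsilyl)oxy]hex-1-yn-3-yl}oxy)silane | CC[C@H](C)[C@H](O[Si](C)(C)C(C)(C)C)C#CO[Si](C(C)C)(C(C)C)C(C)C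
A5 | alternative 2 | 2-[(1S,2S)-1-(tert-butyldimethylsilyloxy)-2-methylbutyl]-5-ethoxy-3-(triisopropylsilyloxy)phenol | CC[C@H](C)[C@H](O[Si](C)(C)C(C)(C)C)c1c(O)cc(OCC)cc1O[Si](C(C)C)(C(C)C)C(C)C
A6 | alternative 3 | 2-({5,7-diacetoxy-2,2-dimethyl-8-[(2S)-2-methylbutanoyl]-2H-chromen-6-yl}methyl)propanedioyl dichloride | O=C(Cl)C(Cc1c(OC(C)=O)c2c(c(C(=O)[C@@H](C)CC)c1OC(C)=O)OC(C)(C)C=C2)C(=O)Cl
A7 | alternative 3 | 3-({5,7-diacetoxy-2,2-dimethyl-8-[(2S)-2-methylbutanoyl]-2H-chromen-6-yl}methyl)-6-ethyl-4-hydroxy-5-methyl-2H-pyran-2-one | CCc1oc(=O)c(Cc2c(OC(C)=O)c3c(c(C(=O)[C@@H](C)CC)c2OC(C)=O)OC(C)(C)C=C3)c(O)c1C
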